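The earlier runs and the new flask were computed for substances that don't exist, noise included.

At 7.50 mM Ctl, the share of Sbt surviving 20 h stays near one value while the charge moves from 75.0 mM to 450 mM: 19.1% in ash, 19.5% in alder, 19.6% in birch. You asked for a quick number, and your hunch is that added Pdt slows the cedar run. Here is what I have.

| setting | alder | ash | birch | elm | cedar |
|---|---|---|---|---|---|
| Sbt | 150 mM | 75.0 mM | 450 mM | 150 mM | 150 mM |
| Ctl | 7.50 mM | 7.50 mM | 7.50 mM | 22.0 mM | 7.50 mM |
| Pdt |  |  |  |  | 120 mM |
| time |  |  |  |  | 20 h |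

| alder run: time / h | alder run: [Sbt] / mM | ash run: time / h | ash run: [Sbt] / mM | birch run: time / h | birch run: [Sbt] / mM | elm run: time / h | elm run: [Sbt] / mM |
|---|---|---|---|---|---|---|---|
| 0.89 | 138.1 | 0.89 | 69.0 | 0.89 | 415.0 | 0.89 | 131.8 |
| 2.7 | 118.8 | 2.7 | 59.1 | 2.7 | 355.0 | 2.7 | 102.3 |
| 5.2 | 95.0 | 5.2 | 47.1 | 5.2 | 286.5 | 5.2 | 72.2 |
| 8.2 | 75.2 | 8.2 | 37.0 | 8.2 | 222.6 | 8.2 | 48.8 |
| 12 | 54.8 | 12 | 27.2 | 12 | 163.2 | 12 | 30.5 |
| 16 | 40.3 | 16 | 20.0 | 16 | 119.4 | 16 | 18.7 |
| 20 | 29.2 | 20 | 14.3 | 20 | 88.1 | 20 | 13.1 |

(standard deviation of a reading: 0.4 mM)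

- the exponent of [Sbt] in the starting rate at the charge of the alder run (at the point where two percent of the Sbt have become Pdt) (one fixed amount of Pdt, the same in the runs compared)
- the exponent of [Ctl] in the starting rate at the charge of the alder run (at the point where two percent of the Sbt have become Pdt)
- Sbt in the cedar run at 20 h, as a share of the Sbt charged

- Overall: Sbt -> Pdt, with Ctl as catalyst.
- Constant volume, constant temperature.
- An order is taken over about fifteen percent of the charge, up and down.

In alder, the logarithm of charge over Sbt left at 20 h, divided by that time, gives 0.0818 /h, the mean first-order constant. I solve the ends of alder too. The first reading gives 0.0929 /h and the last interval 0.0805 /h, so the constant sags a little, and the mean joins the two ends.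

Those surviving shares span a 6.00-fold range of charge, so I take order one in Sbt at fixed Ctl, which is pseudo-first-order behaviour. The first readings of elm and alder give me 0.416 in Ctl.

Cedar is alder with c(Pdt) at 120 mM from the start. Birch has made 0.362 M of Pdt by 20 h, more than that, yet its mean constant is 0.0815 /h. I see no sign of Pdt acting, so I commit to 19.5% at 20 h.

The forecast gives order 1 in Sbt, order 0.48 in Ctl, and 21.3% for cedar, higher than mine. Its ground is “mild competitive inhibition”.

The flask gives 1.0, 0.43 and 19.5%.

    2 Ctl ⇌ Ctl2, settled at all times (86.00 /M)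
    Ctl + Sbt → Pdt + Ctl (12.71 /M/h)
    2 Ctl → 2 L (4.392 /M/h)
    Sbt → Pdt (0.03420 /h)

Each step that consumes Sbt is first order in it, and the constants of such steps add. Cedar's 19.5% means a mean constant of 0.0817 /h, beside alder's 0.0818 /h. The uncatalysed reaction of Sbt to Pdt is one of those steps: the cedar run without that reaction ends at 38.7% instead of 19.5%. That second flask has a mean constant of 0.0475 /h. The difference between the two flasks is 0.0342 /h, close to the 0.0342 /h of the uncatalysed step.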